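**Strategy.** Lactucaxanthin is C2-symmetric, so one C10 end-group unit is made once and joined twice to the C20 dialdehyde crocetindialdehyde by Horner–Wittig olefination. Everything rests on closing each ε ring at C1–C6, the bond between the quaternary gem-dimethyl carbon and the allylic methine that carries the chain. Iron-hydride hydrogen-atom transfer turns an isopropenyl group into the tertiary C1 radical, which adds 6-exo to C6 of an (E)-alkenylphosphine oxide. One operation gives the ring, the quaternary centre, the C6 stereocentre (relayed from the C3 carbinol) and a C7 phosphorus handle for C7=C8. The precursor is an acyclic (Z)-dienyl carbinol, made in three steps from a commercial six-carbon enynol.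

Key step: step 4

Remark: positions are given in carotenoid numbering (C1 gem-dimethyl carbon, C3 carbinol, C4=C5 ring alkene, C6 ring methine, C7=C8 first chain alkene), and crocetindialdehyde is taken as a purchasable C20 building block.

Step 1
Reactants: 1 (2Z)-3-methylpent-2-en-4-yn-1-ol
Product: 2 (2Z)-3-methylpent-2-en-4-ynal
Conditions: activated MnO2 (10 equiv), CH2Cl2, 0 °C to rt, dark; filtered and used at once
Reagents that add atoms: none
Why: Allylic oxidation with activated MnO2 should give the enal without acid or base, so the (Z) geometry of the trisubstituted alkene (the future ring C4=C5 bond) and the terminal alkyne are kept.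

Step 2
Reactants: 2 (2Z)-3-methylpent-2-en-4-ynal; 3 4,4,5,5-tetramethyl-2-(2-methylprop-2-en-1-yl)-1,3,2-dioxaborolane
Product: 5 (4R,5Z)-2,6-dimethylocta-1,5-dien-7-yn-4-ol, via pinacol borate ester 4 (not isolated)
Conditions: (R)-TRIP [(R)-3,3'-bis(2,4,6-triisopropylphenyl)-1,1'-binaphthyl-2,2'-diyl hydrogen phosphate] (5 mol %), 4 Å MS, toluene, −30 °C; aq NaHCO3 work-up
Reagents that add atoms: none
Why: Chiral phosphoric acid-catalysed allylboration through a closed six-membered chair transition state, in which the (R)-catalyst should direct the 2-methylallyl group to the Re face of the aldehyde and so set the future C3 carbinol as R; borate ester 4 is hydrolysed on work-up.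

Step 3
Reactants: 5 (4R,5Z)-2,6-dimethylocta-1,5-dien-7-yn-4-ol; 6 diphenylphosphine oxide
Product: 7 [(1E,3Z,5R)-5-hydroxy-3,7-dimethylocta-1,3,7-trien-1-yl]diphenylphosphine oxide
Conditions: RhCl(PPh3)3 (3 mol %), toluene, rt
Reagents that add atoms: none
Why: Rhodium-catalysed hydrophosphinylation (P–H oxidative addition, syn hydrometalation of the terminal alkyne, reductive elimination) should place phosphorus on the terminal carbon and give the (E)-alkenylphosphine oxide, while both alkenes and the carbinol stay untouched.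

Step 4
Reactants: 7 [(1E,3Z,5R)-5-hydroxy-3,7-dimethylocta-1,3,7-trien-1-yl]diphenylphosphine oxide
Product: 8 {[(1R,4R)-4-hydroxy-2,6,6-trimethylcyclohex-2-en-1-yl]methyl}diphenylphosphine oxide
Conditions: Fe(acac)3 (30 mol %), PhSiH3 (2.5 equiv), EtOH/ethylene glycol (5:1), 0.02 M, 60 °C
Reagents that add atoms: none
Why: An Fe–H species formed from Fe(acac)3 and PhSiH3 should transfer a hydrogen atom to the terminal CH2 of the isopropenyl group, giving the tertiary C1 radical (its two methyl groups are then equivalent, so C1 raises no stereochemical question), which adds to C6, the β-carbon of the (E)-alkenylphosphine oxide; the α-phosphoryl radical at C7 is then reduced and protonated by the alcohol medium. The closest known reaction type is the iron-hydride hydrogen-atom-transfer reductive olefin coupling (radical conjugate addition of Giese type), used here intramolecularly. The six-membered ε ring closes through the C1–C6 bond in the 6-exo-trig mode, with the (Z)-C4=C5 alkene already in place inside the forming ring. The new C6 stereocentre is set by the C3 carbinol through a half-chair transition state in which the hydroxyl is pseudo-equatorial (a pseudo-axial hydroxyl would lie syn to a C1 methyl group) and the extended alkenylphosphine oxide arm is exo, hence pseudo-equatorial, which should place O3 and C7 trans and give 6R from 3R; the protic medium keeps the hydroxyl from hydrogen bonding to the P=O group, which would favour the cis mode. The step needs hydrogen-atom transfer to the electron-rich 1,1-disubstituted alkene and not to the electron-poor diene, which polarity matching secures, and attack at C6 only, which the tether secures because the 4-exo, 5-endo and 7-endo alternatives are strained or electronically mismatched.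

Step 5
Reactants: 8 {[(1R,4R)-4-hydroxy-2,6,6-trimethylcyclohex-2-en-1-yl]methyl}diphenylphosphine oxide (2.2 equiv); 9 crocetindialdehyde
Product: 11 lactucaxanthin [(3R,6R,3'R,6'R)-ε,ε-carotene-3,3'-diol], via bis(β-hydroxyphosphine oxide) adduct 10 (not isolated)
Conditions: n-BuLi (2 equiv per 8), THF, −78 °C; 9, −78 to 0 °C; KOt-Bu, 0 °C to rt; then heptane, 90 °C, crystallisation; argon, dim light
Reagents that add atoms: none
Why: Twofold Horner–Wittig olefination, in which the lithiated phosphine oxide (as its alkoxide dianion) should add to both aldehyde groups, the potassium alkoxides of 10 then lose diphenylphosphinate by syn elimination to form C7=C8 and C7'=C8', and heating equilibrates any (Z) isomers to the all-(E) polyene without touching the four stereocentres.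

**Compound list**

1 | (2Z)-3-methylpent-2-en-4-yn-1-ol | C#C/C(C)=C\CO | starting material
2 | (2Z)-3-methylpent-2-en-4-ynal | C#C/C(C)=C\C=O | intermediate
3 | 4,4,5,5-tetramethyl-2-(2-methylprop-2-en-1-yl)-1,3,2-dioxaborolane | C=C(C)CB1OC(C)(C)C(C)(C)O1 | starting material
4 | 2-{[(4R,5Z)-2,6-dimethylocta-1,5-dien-7-yn-4-yl]oxy}-4,4,5,5-tetramethyl-1,3,2-dioxaborolane | C=C(C)C[C@@H](OB1OC(C)(C)C(C)(C)O1)/C=C(C)\C#C | intermediate
5 | (4R,5Z)-2,6-dimethylocta-1,5-dien-7-yn-4-ol | C=C(C)C[C@@H](O)/C=C(C)\C#C | intermediate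
6 | diphenylphosphine oxide | O=[PH](c1ccccc1)c1ccccc1 | starting material
7 | [(1E,3Z,5R)-5-hydroxy-3,7-dimethylocta-1,3,7-trien-1-yl]diphenylphosphine oxide | C=C(C)C[C@@H](O)/C=C(C)\C=C\P(=O)(c1ccccc1)c1ccccc1 | intermediate
8 | {[(1R,4R)-4-hydroxy-2,6,6-trimethylcyclohex-2-en-1-yl]methyl}diphenylphosphine oxide | CC1=C[C@H](O)CC(C)(C)[C@H]1CP(=O)(c2ccccc2)c3ccccc3 | intermediate
9 | crocetindialdehyde, (2E,4E,6E,8E,10E,12E,14E)-2,6,11,15-tetramethylhexadeca-2,4,6,8,10,12,14-heptaenedial | O=C/C(C)=C/C=C/C(C)=C/C=C/C=C(C)/C=C/C=C(C)/C=O | starting material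
10 | (3R,6R,3'R,6'R)-7,7'-bis(diphenylphosphoryl)-7,8,7',8'-tetrahydro-ε,ε-carotene-3,8,3',8'-tetrol (diastereomer mixture at C7, C8, C7', C8') | CC1=C[C@H](O)CC(C)(C)[C@H]1C(P(=O)(c2ccccc2)c3ccccc3)C(O)/C(C)=C/C=C/C(C)=C/C=C/C=C(C)/C=C/C=C(C)/C(O)C([C@H]4C(C)=C[C@H](O)CC4(C)C)P(=O)(c5ccccc5)c6ccccc6 | intermediate
11 | lactucaxanthin, (3R,6R,3'R,6'R)-ε,ε-carotene-3,3'-diol | CC1=C[C@H](O)CC(C)(C)[C@H]1/C=C/C(C)=C/C=C/C(C)=C/C=C/C=C(C)/C=C/C=C(C)/C=C/[C@H]1C(C)=C[C@H](O)CC1(C)C | target

**Total step count:** 5
**Longest linear sequence:** 5 steps (1 → 2 → 5 → 7 → 8 → 11)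

**Steps most likely to fail**

Step 4 (key step). The radical may close onto the other face of C6, for instance through a transition state with a pseudo-axial alkenyl arm, so that the 3,6-cis isomer forms mainly; the 1,4-relay from C3 to C6 is the least certain element of the route. The fallback is a stereochemical relay through the ring enone and sets out from 2. The (S)-configured phosphoric acid catalyst should give, via pinacol borate ester 2-{[(4S,5Z)-2,6-dimethylocta-1,5-dien-7-yn-4-yl]oxy}-4,4,5,5-tetramethyl-1,3,2-dioxaborolane F1, the enantiomeric carbinol (4S,5Z)-2,6-dimethylocta-1,5-dien-7-yn-4-ol F2. Hydrophosphinylation as in step 3 gives [(1E,3Z,5S)-5-hydroxy-3,7-dimethylocta-1,3,7-trien-1-yl]diphenylphosphine oxide F3. The same ring closure, now used in its cis mode, gives {[(1R,4S)-4-hydroxy-2,6,6-trimethylcyclohex-2-en-1-yl]methyl}diphenylphosphine oxide F4. MnO2 in CH2Cl2 oxidises the allylic alcohol to (4R)-4-[(diphenylphosphoryl)methyl]-3,5,5-trimethylcyclohex-2-en-1-one F5, in which C6 is the only stereocentre. LiBH(s-Bu)3 in THF at −78 °C should then add hydride 1,2 (the β-carbon is fully substituted) and anti to the pseudo-axial C1 methyl group, giving the trans alcohol and coming back to the route at 8.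

Step 5. The hindered α-phosphoryl carbanion may add with erythro selectivity, which leads to (7Z) alkenes that equilibrate poorly, or elimination from the tetra-alkoxide may stall. The fallback is the acylation–reduction variant of the Horner–Wittig reaction, which fixes the threo adduct and hence the (E) alkene; it sets out from 8. The dianion of 8 (n-BuLi, THF, −78 °C, excess base) is acylated with purchased dimethyl crocetinate to give (3R,6R,3'R,6'R)-7,7'-bis(diphenylphosphoryl)-3,3'-dihydroxy-7,8,7',8'-tetrahydro-ε,ε-carotene-8,8'-dione F6. NaBH4 with CeCl3 in MeOH/THF should reduce both ketones to the threo-rich form of 10, and NaH in DMF followed by the same thermal equilibration comes back to the route at 11.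

Step 3. The free hydroxyl is held cis to the alkyne across the (Z)-alkene and may attack the rhodium-bound alkyne (cycloisomerisation to a furan or 2H-pyran), or P–H addition may lose its regiocontrol on the conjugated enyne. The fallback removes the nucleophile and sets out from 5. TBSCl and imidazole in DMF give tert-butyl{[(4R,5Z)-2,6-dimethylocta-1,5-dien-7-yn-4-yl]oxy}dimethylsilane F7. Hydrophosphinylation under the step 3 conditions gives [(1E,3Z,5R)-5-{[tert-butyl(dimethyl)silyl]oxy}-3,7-dimethylocta-1,3,7-trien-1-yl]diphenylphosphine oxide F8, and Bu4NF in THF comes back to the route at 7.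

Further compounds
F1 | step 4 | 2-{[(4S,5Z)-2,6-dimethylocta-1,5-dien-7-yn-4-yl]oxy}-4,4,5,5-tetramethyl-1,3,2-dioxaborolane | C=C(C)C[C@H](OB1OC(C)(C)C(C)(C)O1)/C=C(C)\C#C
F2 | step 4 | (4S,5Z)-2,6-dimethylocta-1,5-dien-7-yn-4-ol | C=C(C)C[C@H](O)/C=C(C)\C#C
F3 | step 4 | [(1E,3Z,5S)-5-hydroxy-3,7-dimethylocta-1,3,7-trien-1-yl]diphenylphosphine oxide | C=C(C)C[C@H](O)/C=C(C)\C=C\P(=O)(c1ccccc1)c1ccccc1
F4 | step 4 | {[(1R,4S)-4-hydroxy-2,6,6-trimethylcyclohex-2-en-1-yl]methyl}diphenylphosphine oxide | CC1=C[C@@H](O)CC(C)(C)[C@H]1CP(=O)(c2ccccc2)c3ccccc3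
F5 | step 4 | (4R)-4-[(diphenylphosphoryl)methyl]-3,5,5-trimethylcyclohex-2-en-1-one | CC1=CC(=O)CC(C)(C)[C@H]1CP(=O)(c2ccccc2)c3ccccc3
F6 | step 5 | (3R,6R,3'R,6'R)-7,7'-bis(diphenylphosphoryl)-3,3'-dihydroxy-7,8,7',8'-tetrahydro-ε,ε-carotene-8,8'-dione | CC1=C[C@H](O)CC(C)(C)[C@H]1C(P(=O)(c2ccccc2)c3ccccc3)C(=O)/C(C)=C/C=C/C(C)=C/C=C/C=C(C)/C=C/C=C(C)/C(=O)C([C@H]4C(C)=C[C@H](O)CC4(C)C)P(=O)(c5ccccc5)c6ccccc6
F7 | step 3 | tert-butyl{[(4R,5Z)-2,6-dimethylocta-1,5-dien-7-yn-4-yl]oxy}dimethylsilane | C=C(C)C[C@@H](O[Si](C)(C)C(C)(C)C)/C=C(C)\C#C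
F8 | step 3 | [(1E,3Z,5R)-5-{[tert-butyl(dimethyl)silyl]oxy}-3,7-dimethylocta-1,3,7-trien-1-yl]diphenylphosphine oxide | C=C(C)C[C@@H](O[Si](C)(C)C(C)(C)C)/C=C(C)\C=C\P(=O)(c1ccccc1)c1ccccc1
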